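The cyclohexane ring (C5–C10; C5 carries the hydroxypropyl group, C10 is quaternary, C9 is the spiro carbon, C8 carries the secondary methyl) is cut at C6–C7 and C8–C9. A rhodium-catalysed cascade joins an isopropenylboronate to a prochiral 3-substituted cyclobutanone: 1,2-addition forms C8–C9, enantioselective β-carbon elimination opens the four-membered ring and fixes C5, and 6-endo conjugate addition forms C6–C7. It exploits the 1,4-relationship of the oxygen-bearing C9 and C6 across the C10–C5 bond. C5 then relays C10, C9 and C8 by substrate control; the tropone ring is grown last from a resorcinol ether by Birch reduction and one-carbon ring expansion.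

Key step: step 3

Remark: atom labels follow drimane numbering (C1–C3 = propanoic acid chain, C4 = carbinol carbon, C11 = CH2 of the dihydrofuran); TBSO = tert-butyldimethylsilyloxy; the SMILES strings are definitive for configuration.
Remark: in step 3 the bisphosphine antipode is the one that a first screen of both antipodes shows to give the (5S) ketone.

Step 1
Reactants: 1 methyl 3,3-dimethoxycyclobutane-1-carboxylate
Product: 3 3-(2-hydroxypropan-2-yl)cyclobutan-1-one, via ketal carbinol 2 (not isolated)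
Conditions: MeMgBr (3 equiv), THF, 0 °C to rt; then 1 M HCl, rt
Reagents that add atoms: methylmagnesium bromide C[Mg]Br; water O
Why: Double Grignard addition to the ester gives the tertiary carbinol and the acidic work-up hydrolyses the dimethyl ketal (acetal hydrolysis); no stereocentre is formed.

Step 2
Reactants: 3 3-(2-hydroxypropan-2-yl)cyclobutan-1-one
Product: 4 3-[2-(TBSO)propan-2-yl]cyclobutan-1-one
Conditions: TBSOTf, 2,6-lutidine, CH2Cl2, −78 °C
Reagents that add atoms: tert-butyldimethylsilyl trifluoromethanesulfonate CC(C)(C)[Si](C)(C)OS(=O)(=O)C(F)(F)F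
Why: Silylation of the tertiary alcohol with the silyl triflate at low temperature should outpace enol silylation of the ketone and masks the carbinol for the enolate, cationic and reducing steps.

Step 3
Reactants: 4 3-[2-(TBSO)propan-2-yl]cyclobutan-1-one; 5 4,4,5,5-tetramethyl-2-(prop-1-en-2-yl)-1,3,2-dioxaborolane
Product: 8 (5S)-5-[2-(TBSO)propan-2-yl]-2-methylcyclohexan-1-one (C2 epimers), via Rh–O cyclobutanolate 6 (not isolated), via alkylrhodium enone 7 (not isolated)
Conditions: [Rh(OH)(cod)]2 (cat.), SEGPHOS (cat.), 5 (1.5 equiv), 1,4-dioxane/H2O (20:1), 60 °C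
Reagents that add atoms: none
Why: Proposed new method: transmetalation gives an isopropenyl–rhodium species that adds to the strained ketone (C8–C9), the cyclobutanolate 6 undergoes β-carbon elimination to the primary alkylrhodium 7 that carries an isopropenyl ketone, and 7 closes by intramolecular 1,4-addition to the CH2 terminus of that enone (C6–C7) before the oxa-π-allyl rhodium is protonated by water. The closest known reactions are the rhodium-catalysed addition/ring opening of arylboronic acids with cyclobutanones and the asymmetric ring opening of 3-arylcyclobutanones followed by conjugate addition of the alkylrhodium to enones, which together show each elementary step. The six-membered ring closes in a 6-endo-trig conjugate addition. C5 is set by the bisphosphine, which differentiates the two enantiotopic carbonyl–CH2 bonds in the β-carbon elimination; C8 forms as a mixture that is erased in step 4. The cascade needs ring closure of 7 to outrun β-hydride elimination and protodemetalation, which the intramolecular, unhindered terminal acceptor and the low water content should secure.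

Step 4
Reactants: 8 (5S)-5-[2-(TBSO)propan-2-yl]-2-methylcyclohexan-1-one
Product: 9 (5S)-5-[2-(TBSO)propan-2-yl]-2-methylcyclohex-2-en-1-one
Conditions: IBX, DMSO/toluene, 65 °C
Reagents that add atoms: none
Why: IBX dehydrogenation proceeds through the more substituted enol, so the C7=C8 enone should form; it removes the C8 mixture and leaves C10 as the only carbon that a kinetic base can enolise.

Step 5
Reactants: 9 (5S)-5-[2-(TBSO)propan-2-yl]-2-methylcyclohex-2-en-1-one
Product: 11 (5S)-5-[2-(TBSO)propan-2-yl]-2,6-dimethylcyclohex-2-en-1-one (C6 epimers), via lithium dienolate 10 (not isolated)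
Conditions: LiN(iPr)2, THF, −78 °C; MeI
Reagents that add atoms: iodomethane CI
Why: Kinetic α′-deprotonation of the enone and methylation of the cross-conjugated dienolate (enolate alkylation); the configuration at C10 is irrelevant because it is planarised again in step 6.

Step 6
Reactants: 11 (5S)-5-[2-(TBSO)propan-2-yl]-2,6-dimethylcyclohex-2-en-1-one
Product: 13 (5S,6R)-6-allyl-5-[2-(TBSO)propan-2-yl]-2,6-dimethylcyclohex-2-en-1-one, via lithium dienolate 12 (not isolated)
Conditions: LiN(iPr)2, THF/DMPU, −78 °C; allyl bromide, −78 to 0 °C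
Reagents that add atoms: allyl bromide C=CCBr
Why: Enolate alkylation in which allyl bromide should approach the dienolate anti to the bulky C5 substituent, so the allyl group ends trans and the methyl cis to it and the quaternary C10 centre is set.

Step 7
Reactants: 14 1,3-dimethoxy-2-methylbenzene
Product: 16 1,3-dimethoxy-2,4-dimethylbenzene, via aryllithium 15 (not isolated)
Conditions: n-BuLi, TMEDA, Et2O, 0 °C; MeI
Reagents that add atoms: iodomethane CI
Why: Directed ortho-metalation next to a methoxy group followed by methylation gives the 2,4-dimethyl pattern of the future seven-membered ring.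

Step 8
Reactants: 16 1,3-dimethoxy-2,4-dimethylbenzene
Product: 17 1-(chloromethyl)-2,4-dimethoxy-3,5-dimethylbenzene
Conditions: (CH2O)n, conc. HCl, AcOH, 40 °C
Reagents that add atoms: formaldehyde C=O; hydrogen chloride Cl
Why: Blanc chloromethylation should attack the only ring position that is ortho and para to the two methoxy groups and installs the future C11.

Step 9
Reactants: 13 (5S,6R)-6-allyl-5-[2-(TBSO)propan-2-yl]-2,6-dimethylcyclohex-2-en-1-one; 17 1-(chloromethyl)-2,4-dimethoxy-3,5-dimethylbenzene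
Product: 19 (5S,6R)-6-allyl-1-(2,4-dimethoxy-3,5-dimethylbenzyl)-5-[2-(TBSO)propan-2-yl]-2,6-dimethylcyclohex-2-en-1-ol (C1 epimers), via benzylmagnesium chloride 18 (not isolated)
Conditions: 17, Mg, THF, 0 °C; CeCl3, THF, −78 °C; then 13; NH4Cl work-up
Reagents that add atoms: none
Why: Grignard 1,2-addition in which the organocerium variant suppresses enolisation and conjugate addition; the new C9 carbinol centre may form as a mixture because it ionises in step 11.

Step 10
Reactants: 19 tertiary allylic alcohol with the dimethoxyarene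
Product: 20 the corresponding 2,4-dimethoxy-3,5-dimethylcyclohexa-1,4-dien-1-yl compound (C3 epimers)
Conditions: Li, NH3 (l), THF, t-BuOH, −78 °C; NH4Cl
Reagents that add atoms: none
Why: Birch reduction of a 1,3-dimethoxyarene protonates the carbon between the methoxy groups and the one para to it and gives the 1,5-dimethoxy-1,4-diene (a masked 1,3-dione), while isolated alkenes, the alkoxide and the silyl ether should not be reduced.

Step 11
Reactants: 20 bis(enol ether) diene
Product: 22 6′-allyl-5′-[2-(TBSO)propan-2-yl]-2′,5,6′,7-tetramethyl-3,3a,4,5-tetrahydro-6H-spiro[1-benzofuran-2,1′-cyclohex[2]en]-6-one, via hydroxy dione 21 (not isolated)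
Conditions: 1 M HCl, THF, 0 °C; then camphorsulfonic acid (cat.), CH2Cl2, 0 °C
Reagents that add atoms: water O
Why: Enol ether hydrolysis unmasks the 1,3-dione, the tertiary allylic alcohol ionises, and the dione enol oxygen captures the allyl cation at C9 in a 5-exo cycloetherification from the face opposite the pseudo-axial C10 methyl, which sets C9 with oxygen trans to that methyl.

Step 12
Reactants: 22 allyl spiro vinylogous ester
Product: 24 the 3-hydroxypropyl analogue of 22, via alkylborane 23 (not isolated)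
Conditions: 9-BBN, THF, 0 °C to rt; then 30% H2O2, aq. NaOAc, 0 °C
Reagents that add atoms: hydrogen peroxide OO
Why: Hydroboration–oxidation in which 9-BBN should select the monosubstituted alkene over the hindered trisubstituted one and the vinylogous ester and gives the anti-Markovnikov primary alcohol.

Step 13
Reactants: 24 primary alcohol
Product: 25 the propanoic acid analogue of 22
Conditions: TEMPO (cat.), PhI(OAc)2, MeCN/H2O, rt
Reagents that add atoms: water O
Why: TEMPO/PhI(OAc)2 oxidation takes the primary alcohol through the aldehyde hydrate to the carboxylic acid without touching the ring alkene or the silyl ether.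

Step 14
Reactants: 25 unsaturated acid
Product: 26 3-{5′-[2-(TBSO)propan-2-yl]-2′,5,6′,7-tetramethyl-6-oxo-3,3a,4,5-tetrahydro-6H-spiro[1-benzofuran-2,1′-cyclohexan]-6′-yl}propanoic acid
Conditions: H2 (1 atm), [Ir(cod)(PCy3)(py)]PF6 (cat.), CH2Cl2, rt
Reagents that add atoms: none
Why: Directed homogeneous hydrogenation in which the cationic iridium catalyst binds the carboxyl and ether oxygens on the face opposite the axial C10 methyl and the C11 methylene, so hydrogen should add to C8 from that face and the C8 methyl ends cis to the C10 methyl.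

Step 15
Reactants: 26 saturated spiro vinylogous ester acid
Product: 28 trimethylsilyl dienol ether trimethylsilyl ester of 26, via dilithium dienolate 27 (not isolated)
Conditions: LiN(iPr)2 (2.2 equiv), THF, −78 °C; Me3SiCl
Reagents that add atoms: chlorotrimethylsilane C[Si](C)(C)Cl
Why: Kinetic α′-deprotonation of the vinylogous ester at the CH(CH3) next to the carbonyl (as in Stork–Danheiser alkylation) and O-silylation give the 1-alkoxy-3-silyloxy diene; the acid is carried as its silyl ester.

Step 16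
Reactants: 28 bis-silyl compound
Product: 30 3-{6-bromo-5′-[2-(TBSO)propan-2-yl]-2′,5,6′,8-tetramethyl-7-oxo-3,3a,4,7-tetrahydrospiro[cyclohepta[b]furan-2,1′-cyclohexan]-6′-yl}propanoic acid, via dibromocyclopropane 29 (not isolated)
Conditions: CHBr3, KOtBu, pentane/THF, −20 °C to rt; dilute aqueous acid work-up
Reagents that add atoms: bromoform BrC(Br)Br
Why: Dibromocarbene cyclopropanation of the terminal silyl enol ether bond, the more electron-rich one of the diene, followed by electrocyclic ring opening with loss of bromide and the silyl group (halocarbene one-carbon ring expansion) should give the 2-bromocycloheptadienone.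

Step 17
Reactants: 30 bromo dienone
Product: 31 3-{6-bromo-5′-[2-(TBSO)propan-2-yl]-2′,5,6′,8-tetramethyl-7-oxo-3H,7H-spiro[cyclohepta[b]furan-2,1′-cyclohexan]-6′-yl}propanoic acid
Conditions: DDQ, 1,4-dioxane, 80 °C
Reagents that add atoms: none
Why: DDQ dehydrogenation of the CH2–CH unit between the two enone arms is driven by formation of the aromatic tropone.

Step 18
Reactants: 31 bromotropone
Product: 32 3-{5′-[2-(TBSO)propan-2-yl]-6-(methoxycarbonyl)-2′,5,6′,8-tetramethyl-7-oxo-3H,7H-spiro[cyclohepta[b]furan-2,1′-cyclohexan]-6′-yl}propanoic acid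
Conditions: Pd(OAc)2 (cat.), Xantphos (cat.), CO (1 atm), MeOH, Et3N, DMF, 70 °C
Reagents that add atoms: carbon monoxide [C-]#[O+]; methanol CO
Why: Palladium-catalysed alkoxycarbonylation (oxidative addition into the 2-bromotropone C–Br bond, CO insertion, methanolysis) installs the methyl ester next to the ring carbonyl while the side-chain acid stays free.

Step 19
Reactants: 32 silyl-protected tropone ester
Product: 33 CNP0448476.4
Conditions: HF·pyridine, THF, 0 °C to rt
Reagents that add atoms: none
Why: Fluoride-mediated desilylation of the tertiary silyl ether under mildly acidic conditions should leave the tropone, its enol ether linkage and the methyl ester intact.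

Compound list
1 | methyl 3,3-dimethoxycyclobutane-1-carboxylate | COC(=O)C1CC(OC)(OC)C1 | starting material
2 | 2-(3,3-dimethoxycyclobutyl)propan-2-ol | CC(C)(O)C1CC(OC)(OC)C1 | intermediate
3 | 3-(2-hydroxypropan-2-yl)cyclobutan-1-one | CC(C)(O)C1CC(=O)C1 | intermediate
4 | 3-[2-(TBSO)propan-2-yl]cyclobutan-1-one | CC(C)(O[Si](C)(C)C(C)(C)C)C1CC(=O)C1 | intermediate
5 | 4,4,5,5-tetramethyl-2-(prop-1-en-2-yl)-1,3,2-dioxaborolane | CC(=C)B1OC(C)(C)C(C)(C)O1 | starting material
6 | Rh–O alkoxide of 1-(prop-1-en-2-yl)-3-[2-(TBSO)propan-2-yl]cyclobutan-1-ol (ligand set omitted) | CC(=C)C1(O[Rh])CC(C1)C(C)(C)O[Si](C)(C)C(C)(C)C | intermediate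
7 | ring-opened primary alkylrhodium isopropenyl ketone with C5 set (ligand set omitted) | [Rh]C[C@H](C(C)(C)O[Si](C)(C)C(C)(C)C)CC(=O)C(C)=C | intermediate
8 | (5S)-5-[2-(TBSO)propan-2-yl]-2-methylcyclohexan-1-one (C2 epimers) | O=C1C(C)CC[C@H](C(C)(C)O[Si](C)(C)C(C)(C)C)C1 | intermediate
9 | (5S)-5-[2-(TBSO)propan-2-yl]-2-methylcyclohex-2-en-1-one | O=C1C(C)=CC[C@H](C(C)(C)O[Si](C)(C)C(C)(C)C)C1 | intermediate
10 | lithium α′-dienolate of 9 | [Li]OC1=C[C@@H](C(C)(C)O[Si](C)(C)C(C)(C)C)CC=C1C | intermediate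
11 | (5S)-5-[2-(TBSO)propan-2-yl]-2,6-dimethylcyclohex-2-en-1-one (C6 epimers) | O=C1C(C)=CC[C@H](C(C)(C)O[Si](C)(C)C(C)(C)C)C1C | intermediate
12 | lithium α′-dienolate of 11 | [Li]OC1=C(C)[C@@H](C(C)(C)O[Si](C)(C)C(C)(C)C)CC=C1C | intermediate
13 | (5S,6R)-6-allyl-5-[2-(TBSO)propan-2-yl]-2,6-dimethylcyclohex-2-en-1-one | O=C1C(C)=CC[C@H](C(C)(C)O[Si](C)(C)C(C)(C)C)[C@@]1(C)CC=C | intermediate
14 | 1,3-dimethoxy-2-methylbenzene (2,6-dimethoxytoluene) | COc1cccc(OC)c1C | starting material
15 | (2,4-dimethoxy-3-methylphenyl)lithium | [Li]c1ccc(OC)c(C)c1OC | intermediate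
16 | 1,3-dimethoxy-2,4-dimethylbenzene | COc1ccc(C)c(OC)c1C | intermediate
17 | 1-(chloromethyl)-2,4-dimethoxy-3,5-dimethylbenzene | ClCc1cc(C)c(OC)c(C)c1OC | intermediate
18 | (2,4-dimethoxy-3,5-dimethylbenzyl)magnesium chloride | Cl[Mg]Cc1cc(C)c(OC)c(C)c1OC | intermediate
19 | (5S,6R)-6-allyl-1-(2,4-dimethoxy-3,5-dimethylbenzyl)-5-[2-(TBSO)propan-2-yl]-2,6-dimethylcyclohex-2-en-1-ol (C1 epimers) | OC1(Cc2cc(C)c(OC)c(C)c2OC)C(C)=CC[C@H](C(C)(C)O[Si](C)(C)C(C)(C)C)[C@@]1(C)CC=C | intermediate
20 | (5S,6R)-6-allyl-1-[(2,4-dimethoxy-3,5-dimethylcyclohexa-1,4-dien-1-yl)methyl]-5-[2-(TBSO)propan-2-yl]-2,6-dimethylcyclohex-2-en-1-ol (epimers at C1 and at the diene CH) | OC1(CC2=C(OC)C(C)C(OC)=C(C)C2)C(C)=CC[C@H](C(C)(C)O[Si](C)(C)C(C)(C)C)[C@@]1(C)CC=C | intermediate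
21 | 4-{[(5S,6R)-6-allyl-1-hydroxy-5-[2-(TBSO)propan-2-yl]-2,6-dimethylcyclohex-2-en-1-yl]methyl}-2,6-dimethylcyclohexane-1,3-dione (epimers at the carbinol and dione CH centres) | OC1(CC2CC(C)C(=O)C(C)C2=O)C(C)=CC[C@H](C(C)(C)O[Si](C)(C)C(C)(C)C)[C@@]1(C)CC=C | intermediate
22 | 6′-allyl-5′-[2-(TBSO)propan-2-yl]-2′,5,6′,7-tetramethyl-3,3a,4,5-tetrahydro-6H-spiro[1-benzofuran-2,1′-cyclohex[2]en]-6-one; drimane labels 5S and 10R; C9 oxygen trans to the C10 methyl; C3a and C5 epimers | O=C1C(C)CC2C(=C1C)O[C@@]3(C2)C(C)=CC[C@H](C(C)(C)O[Si](C)(C)C(C)(C)C)[C@@]3(C)CC=C | intermediate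
23 | B-alkyl-9-borabicyclo[3.3.1]nonane from hydroboration of the allyl group of 22 | O=C1C(C)CC2C(=C1C)O[C@@]3(C2)C(C)=CC[C@H](C(C)(C)O[Si](C)(C)C(C)(C)C)[C@@]3(C)CCCB4C5CCCC4CCC5 | intermediate
24 | 3-hydroxypropyl analogue of 22 (same configuration) | O=C1C(C)CC2C(=C1C)O[C@@]3(C2)C(C)=CC[C@H](C(C)(C)O[Si](C)(C)C(C)(C)C)[C@@]3(C)CCCO | intermediate
25 | 2-carboxyethyl analogue of 22 (same configuration) | O=C1C(C)CC2C(=C1C)O[C@@]3(C2)C(C)=CC[C@H](C(C)(C)O[Si](C)(C)C(C)(C)C)[C@@]3(C)CCC(=O)O | intermediate
26 | 3-{5′-[2-(TBSO)propan-2-yl]-2′,5,6′,7-tetramethyl-6-oxo-3,3a,4,5-tetrahydro-6H-spiro[1-benzofuran-2,1′-cyclohexan]-6′-yl}propanoic acid; drimane labels 5S 8R 9S 10R; C3a and C5 epimers | O=C1C(C)CC2C(=C1C)O[C@@]3(C2)[C@H](C)CC[C@H](C(C)(C)O[Si](C)(C)C(C)(C)C)[C@@]3(C)CCC(=O)O | intermediate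
27 | dilithium carboxylate α′-dienolate of 26 | [Li]OC1=C(C)CC2C(=C1C)O[C@@]3(C2)[C@H](C)CC[C@H](C(C)(C)O[Si](C)(C)C(C)(C)C)[C@@]3(C)CCC(=O)O[Li] | intermediate
28 | trimethylsilyl dienol ether trimethylsilyl ester of 26 | C[Si](C)(C)OC1=C(C)CC2C(=C1C)O[C@@]3(C2)[C@H](C)CC[C@H](C(C)(C)O[Si](C)(C)C(C)(C)C)[C@@]3(C)CCC(=O)O[Si](C)(C)C | intermediate
29 | dibromocyclopropane adduct of 28 at the silyl enol ether bond | C[Si](C)(C)OC12C(C)(C1(Br)Br)CC3C(=C2C)O[C@@]4(C3)[C@H](C)CC[C@H](C(C)(C)O[Si](C)(C)C(C)(C)C)[C@@]4(C)CCC(=O)O[Si](C)(C)C | intermediate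
30 | 3-{6-bromo-5′-[2-(TBSO)propan-2-yl]-2′,5,6′,8-tetramethyl-7-oxo-3,3a,4,7-tetrahydrospiro[cyclohepta[b]furan-2,1′-cyclohexan]-6′-yl}propanoic acid; 5S 8R 9S 10R; C3a epimers | O=C1C(Br)=C(C)CC2C(=C1C)O[C@@]3(C2)[C@H](C)CC[C@H](C(C)(C)O[Si](C)(C)C(C)(C)C)[C@@]3(C)CCC(=O)O | intermediate
31 | 3-{6-bromo-5′-[2-(TBSO)propan-2-yl]-2′,5,6′,8-tetramethyl-7-oxo-3H,7H-spiro[cyclohepta[b]furan-2,1′-cyclohexan]-6′-yl}propanoic acid; 5S 8R 9S 10R | Brc1c(C)cc2c(c(C)c1=O)O[C@@]1(C2)[C@H](C)CC[C@H](C(C)(C)O[Si](C)(C)C(C)(C)C)[C@@]1(C)CCC(=O)O | intermediate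
32 | 3-{5′-[2-(TBSO)propan-2-yl]-6-(methoxycarbonyl)-2′,5,6′,8-tetramethyl-7-oxo-3H,7H-spiro[cyclohepta[b]furan-2,1′-cyclohexan]-6′-yl}propanoic acid; 5S 8R 9S 10R | COC(=O)c1c(C)cc2c(c(C)c1=O)O[C@@]1(C2)[C@H](C)CC[C@H](C(C)(C)O[Si](C)(C)C(C)(C)C)[C@@]1(C)CCC(=O)O | intermediate
33 | CNP0448476.4: 3-{5′-(2-hydroxypropan-2-yl)-6-(methoxycarbonyl)-2′,5,6′,8-tetramethyl-7-oxo-3H,7H-spiro[cyclohepta[b]furan-2,1′-cyclohexan]-6′-yl}propanoic acid; drimane labels 5S 8R 9S 10R | COC(=O)c1c(C)cc2c(c(C)c1=O)O[C@@]1(C2)[C@H](C)CC[C@H](C(C)(C)O)[C@@]1(C)CCC(=O)O | target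

Total step count: 19. Longest linear sequence: 17 steps (steps 1–6 and 9–19, from 1 to 33); steps 7 and 8 are a two-step side branch.

Steps most likely to fail

Step 3 (key step, new cascade). The alkylrhodium intermediate may undergo β-hydride elimination or protodemetalation before it closes the ring, and the ligand may discriminate the two enantiotopic ring bonds poorly. The fallback sets out from 4 and comes back at 11. Enantiotopic α-deprotonation of 4 with the chiral amide LiN[CH(CH3)Ph]2 (whichever enantiomer leads to the 5S series) in the presence of Me3SiCl should give the scalemic silyl enol ether F1. Cleavage with MeLi and methylation with MeI should give the 2-methylcyclobutanone F2. Nickel-catalysed insertion of 1-(benzyldimethylsilyl)prop-1-yne into the less hindered acyl–CH2 bond (Ni(cod)2, PCy3, toluene, 100 °C; oxidative cyclisation, β-carbon elimination, reductive elimination) should give the silyl enone F3, with silicon on C7 and the methyl on C8. Protodesilylation with Bu4NF then gives 11, so steps 4 and 5 are not needed.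

Step 10 (dissolving-metal reduction). Reductive cleavage of the tertiary allylic C–O bond or incomplete reduction of the pentasubstituted arene may compete. The fallback sets out from 13 and comes back at 21, with no arene and no dissolving metal. Corey–Chaykovsky epoxidation of 13 (Me3S+ I−, n-BuLi, THF) should give the vinyl spiro-epoxide F4. The dianion (LiN(iPr)2, 2 equiv) of 2,4-dimethylcyclohexane-1,3-dione F5, itself made from commercial 2-methylcyclohexane-1,3-dione by γ-methylation of its dianion, should open F4 at the CH2 terminus through its γ-carbon and give 21 after work-up. The acid-mediated ring closure of step 11 then follows.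

Step 16 (carbene ring expansion). The carbene may add to the ring enol ether instead of the silyl enol ether, or the alkoxide may desilylate the enol ether before cyclopropanation. The fallback sets out from 28 and comes back at 32. Simmons–Smith cyclopropanation (Et2Zn, CH2I2) of the silyl enol ether should give the siloxycyclopropane F6. Ito–Saegusa ring expansion (FeCl3, DMF; then NaOAc, MeOH) should give the cycloheptadienone F7. α-Iodination (I2, pyridine, CH2Cl2) should give the iodo dienone F8, and DDQ as in step 17 the iodotropone F9. Methoxycarbonylation as in step 18 then gives 32.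

Further compounds
F1 | step 3 | 1-(trimethylsilyloxy)-3-[2-(TBSO)propan-2-yl]cyclobut-1-ene (scalemic; ring CH configured as C5 of 11) | C[Si](C)(C)OC1=C[C@@H](C(C)(C)O[Si](C)(C)C(C)(C)C)C1
F2 | step 3 | 2-methyl-3-[2-(TBSO)propan-2-yl]cyclobutan-1-one (C3 configured as C5 of 11; C2 epimers) | O=C1C[C@H](C(C)(C)O[Si](C)(C)C(C)(C)C)C1C
F3 | step 3 | (5S)-3-(benzyldimethylsilyl)-5-[2-(TBSO)propan-2-yl]-2,6-dimethylcyclohex-2-en-1-one (C6 epimers) | O=C1C(C)=C([Si](C)(C)Cc2ccccc2)C[C@H](C(C)(C)O[Si](C)(C)C(C)(C)C)C1C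
F4 | step 10 | (7S,8R)-8-allyl-4,8-dimethyl-7-[2-(TBSO)propan-2-yl]-1-oxaspiro[2.5]oct-4-ene (spiro epimers) | C1OC12C(C)=CC[C@H](C(C)(C)O[Si](C)(C)C(C)(C)C)[C@@]2(C)CC=C
F5 | step 10 | 2,4-dimethylcyclohexane-1,3-dione | CC1CCC(=O)C(C)C1=O
F6 | step 16 | siloxycyclopropane from CH2 transfer to the silyl enol ether bond of 28 | C[Si](C)(C)OC12CC1(C)CC3C(=C2C)O[C@@]4(C3)[C@H](C)CC[C@H](C(C)(C)O[Si](C)(C)C(C)(C)C)[C@@]4(C)CCC(=O)O[Si](C)(C)C
F7 | step 16 | debromo analogue of 30 (H on the ring carbon next to the carbonyl) | O=C1C=C(C)CC2C(=C1C)O[C@@]3(C2)[C@H](C)CC[C@H](C(C)(C)O[Si](C)(C)C(C)(C)C)[C@@]3(C)CCC(=O)O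
F8 | step 16 | iodo analogue of 30 | O=C1C(I)=C(C)CC2C(=C1C)O[C@@]3(C2)[C@H](C)CC[C@H](C(C)(C)O[Si](C)(C)C(C)(C)C)[C@@]3(C)CCC(=O)O
F9 | step 16 | iodo analogue of 31 | Ic1c(C)cc2c(c(C)c1=O)O[C@@]1(C2)[C@H](C)CC[C@H](C(C)(C)O[Si](C)(C)C(C)(C)C)[C@@]1(C)CCC(=O)O
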